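The benzene ring is assembled, not bought: a Dötz benzannulation joins 1-heptadecyne, a benzyloxy(2-methoxyvinyl)carbene pentacarbonylchromium complex and one of its CO ligands. The step exploits the para oxygen pair of the ring: the acetylated oxygen on C2, wedged between pentadecyl-bearing C1 and methoxy-bearing C3, and the free oxygen on C5, between the CH carbons C4 and C6. One operation forms C5–C6, C1–C2 and C2–C3 and delivers the two oxygens already distinct, C2–OH free and C5–O benzylated, so acetylation in the same flask and a closing hydrogenolysis give the target. The precursor is a three-carbon push–pull carbene made from (Z)-2-methoxyvinyllithium and Cr(CO)6.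

Key step: step 5

Assumption: chromium carbonyls are written in SMILES with cumulated Cr=C=O bonds as a valence-bond shorthand, and a residual E content in 5 is harmless because the alkene geometry is erased in step 5.

Step 1
Reactants: 1 1-bromopentadecane; 2 lithium acetylide ethylenediamine complex (LiC≡CH·H2NCH2CH2NH2)
Product: 3 1-heptadecyne
Conditions: 2 (1.3 equiv), DMSO–THF, 0 °C → rt
Reagents that add atoms: none
Why: SN2 alkylation of a terminal acetylide by an unhindered primary bromide in a dipolar aprotic medium, a standard two-carbon chain extension in which the amine-complexed monolithium acetylide avoids double alkylation.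

Step 2
Reactants: 4 bromoacetaldehyde dimethyl acetal
Product: 5 (Z)-1-bromo-2-methoxyethene
Conditions: TMSOTf (1.1 equiv), iPr2NEt (1.2 equiv), CH2Cl2, −20 °C → rt; pentane, filtration; fractional distillation
Reagents that add atoms: none
Why: Silyl-triflate-mediated conversion of an acetal into an enol ether (ionisation of one methoxy group, then removal of a CH2Br proton from the oxocarbenium ion by the hindered amine), with the cis isomer, generally preferred by 1,2-diheteroatom alkenes, enriched by distillation.

Step 3
Reactants: 5 (Z)-1-bromo-2-methoxyethene; 6 chromium hexacarbonyl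
Product: 9 tetramethylammonium pentacarbonyl[(Z)-3-methoxyacryloyl]chromate, via (Z)-2-methoxyvinyllithium 7 (not isolated), via Li[(CO)5CrC(O)CH=CHOMe] 8 (not isolated)
Conditions: t-BuLi (2.0 equiv), Et2O, −78 °C; cannulation onto Cr(CO)6 in THF, −78 → 0 °C; evaporation; Me4NBr, degassed H2O, 0 °C, extraction into CH2Cl2
Reagents that add atoms: tetramethylammonium bromide C[N+](C)(C)C.[Br-]
Why: Stereoretentive bromine–lithium exchange followed by the first half of the Fischer carbene synthesis (organolithium addition to a CO ligand); in the Z lithium species Li and OMe are syn, so anti β-elimination is geometrically denied and oxygen chelation adds stability, and salt metathesis gives a weighable acylate.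

Step 4
Reactants: 9 tetramethylammonium pentacarbonyl[(Z)-3-methoxyacryloyl]chromate
Product: 11 pentacarbonyl[(2Z)-1-(benzyloxy)-3-methoxyprop-2-en-1-ylidene]chromium, via (CO)5Cr=C(OAc)CH=CHOMe 10 (not isolated)
Conditions: AcBr (1.0 equiv), CH2Cl2, −40 °C; BnOH (1.05 equiv), −40 → −10 °C; cold silica filtration under Ar, carried on the same day
Reagents that add atoms: benzyl alcohol OCc1ccccc1
Why: Acylation–alcoholysis route to Fischer carbene complexes bearing alkoxy groups other than methoxy, in which the acylmetalate oxygen is acetylated and the very electrophilic acyloxycarbene carbon undergoes addition–elimination with the alcohol faster than its β-carbon can be attacked at this temperature.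

Step 5
Reactants: 3 1-heptadecyne; 11 pentacarbonyl[(2Z)-1-(benzyloxy)-3-methoxyprop-2-en-1-ylidene]chromium
Product: 13 4-benzyloxy-2-methoxy-6-pentadecylphenyl acetate, via 4-benzyloxy-2-methoxy-6-pentadecylphenol 12 (not isolated)
Conditions: 3 (1.5 equiv), t-BuOMe (0.3 M in 11), Ar, 50 °C until 11 is consumed; then Ac2O, Et3N, DMAP (cat.), 0 °C → rt; then air, daylight, silica filtration (no oxidising work-up)
Reagents that add atoms: acetic anhydride CC(=O)OC(C)=O
Why: Proposed new method: loss of one cis CO ligand on warming (the Z-methoxy oxygen may hold the vacant site as a hemilabile donor) lets 3 coordinate and insert into the Cr=C bond with its CH end bonded to the carbene carbon (C5–C6), after which a CO ligand migrates to the new pentadecyl-bearing carbene carbon (C1–C2) and gives a chromium-bound dienylketene. The only ring closes by 6π electrocyclisation of that ketene, its carbonyl carbon C2 bonding to the methoxy-bearing vinyl terminus C3, and the cyclohexa-2,4-dienone so formed tautomerises by loss of the C3 hydrogen to phenol 12, which is acetylated in the flask before air is admitted. The closest known reaction type is the Dötz benzannulation of alkenyl(alkoxy)carbene chromium complexes with terminal alkynes, including capture of the new phenol by Ac2O in the same pot; not yet shown is its use on a β-alkoxy-substituted, push–pull alkenylcarbene. No stereocentre is created and the enol ether geometry disappears on aromatisation, and since β,β-disubstituted alkenyl complexes are known to ring-close, an inward-pointing methoxy group should not stop the closure. The step needs regioselective insertion, which the size gap between H and C15H31 on the alkyne secures by placing the large group next to the CO-derived carbon, and it needs CO uptake to beat five-ring formation, which is favoured by chromium as the metal, a weakly coordinating ether solvent, a high alkyne concentration and a methoxy donor far weaker than the amino groups known to suppress CO insertion.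

Step 6
Reactants: 13 4-benzyloxy-2-methoxy-6-pentadecylphenyl acetate
Product: 14 4-hydroxy-2-methoxy-6-pentadecylphenyl acetate (target)
Conditions: H2 (1 atm), 10% Pd/C, EtOAc, rt
Reagents that add atoms: none
Why: Catalytic hydrogenolysis of a benzyl aryl ether under neutral conditions, which leaves the aryl acetate, the aryl methyl ether and the saturated chain untouched and supplies no acid or base that could cleave or transfer the acetyl group.

Compound list
1 | 1-bromopentadecane | CCCCCCCCCCCCCCCBr | starting material
2 | lithium acetylide ethylenediamine complex | [Li]C#C.NCCN | starting material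
3 | 1-heptadecyne | CCCCCCCCCCCCCCCC#C | intermediate
4 | bromoacetaldehyde dimethyl acetal (2-bromo-1,1-dimethoxyethane) | COC(OC)CBr | starting material
5 | (Z)-1-bromo-2-methoxyethene | CO/C=C\Br | intermediate
6 | chromium hexacarbonyl | O=C=[Cr](=C=O)(=C=O)(=C=O)(=C=O)=C=O | starting material
7 | (Z)-2-methoxyvinyllithium | CO/C=C\[Li] | intermediate
8 | lithium pentacarbonyl[(Z)-3-methoxyacryloyl]chromate | CO/C=C\C([O-])=[Cr](=C=O)(=C=O)(=C=O)(=C=O)=C=O.[Li+] | intermediate
9 | tetramethylammonium pentacarbonyl[(Z)-3-methoxyacryloyl]chromate | CO/C=C\C([O-])=[Cr](=C=O)(=C=O)(=C=O)(=C=O)=C=O.C[N+](C)(C)C | intermediate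
10 | pentacarbonyl[(2Z)-1-acetoxy-3-methoxyprop-2-en-1-ylidene]chromium | CO/C=C\C(OC(C)=O)=[Cr](=C=O)(=C=O)(=C=O)(=C=O)=C=O | intermediate
11 | pentacarbonyl[(2Z)-1-(benzyloxy)-3-methoxyprop-2-en-1-ylidene]chromium | CO/C=C\C(OCc1ccccc1)=[Cr](=C=O)(=C=O)(=C=O)(=C=O)=C=O | intermediate
12 | 4-benzyloxy-2-methoxy-6-pentadecylphenol | CCCCCCCCCCCCCCCc1cc(OCc2ccccc2)cc(OC)c1O | intermediate
13 | 4-benzyloxy-2-methoxy-6-pentadecylphenyl acetate | CCCCCCCCCCCCCCCc1cc(OCc2ccccc2)cc(OC)c1OC(C)=O | intermediate
14 | 4-hydroxy-2-methoxy-6-pentadecylphenyl acetate | CCCCCCCCCCCCCCCc1cc(O)cc(OC)c1OC(C)=O | target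

Total step count: 6.
Longest linear sequence: 5 steps (4 → 5 → 9 → 11 → 13 → 14).

Steps most likely to fail

Step 5. The donor-stabilised carbene may shed CO too slowly and decay on heating. The vinylcarbene formed after alkyne insertion may also cyclise without taking up CO, so that five-membered rings form at the expense of the arene. The fallback buys the ring and uses only known reactions; it sets out from 1 and comes back at 12.
- Zinc insertion into 1 (Zn dust, LiCl, THF, 50 °C) would give pentadecylzinc bromide F1.
- Commercial 5-bromovanillin F2 would be acetylated (Ac2O, pyridine) to 2-bromo-4-formyl-6-methoxyphenyl acetate F3.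
- Negishi coupling of the two (Pd(OAc)2, SPhos, THF) would give 4-formyl-2-methoxy-6-pentadecylphenyl acetate F4.
- NaOH and H2O2 in THF–water would first saponify the ester to 4-hydroxy-3-methoxy-5-pentadecylbenzaldehyde F5. In the same flask a Dakin oxidation would then give 2-methoxy-6-pentadecylbenzene-1,4-diol F6 (Na2S2O4 in the work-up).
- One equivalent of BnBr with K2CO3 in acetone under argon (Williamson etherification) should alkylate the open hydroxyl between the two ring CH positions in preference to the flanked, hydrogen-bonded one. This gives 12, which is acetylated as in the second half of step 5.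

Step 4. Benzyl alcohol may attack the β-carbon of the push–pull system, which scrambles the two alkoxy groups. The acyloxycarbene may also collapse before alcoholysis. The fallback drops the benzyl group and separates the two oxygens by steric hindrance at the end; it sets out from 9 (together with 3) and comes back at 14.
- O-Methylation of 9 with MeOTf (CH2Cl2, 0 °C), the most dependable closing of a Fischer carbene synthesis, would give pentacarbonyl[(2Z)-1,3-dimethoxyprop-2-en-1-ylidene]chromium F7.
- Benzannulation with 3 as in step 5 would give 2,4-dimethoxy-6-pentadecylphenol F8. This is oxidised without isolation by Ce(NH4)2(NO3)6 in aqueous MeCN to 2-methoxy-6-pentadecyl-1,4-benzoquinone F9.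
- Reductive acetylation (Zn dust, Ac2O, Et3N) would give 2-methoxy-6-pentadecylbenzene-1,4-diyl diacetate F10.
- One equivalent of pyrrolidine at 0 °C should cleave the unhindered acetate between the two ring CH positions and spare the doubly ortho-substituted one, giving 14.

Step 3. Dehydrobromination or deprotonation may compete with the halogen–metal exchange. The vinyllithium may also lose lithium methoxide before the sparingly soluble carbonyl captures it. The fallback inverts the polarity (nucleophilic chromium, electrophilic acyl carbon); it sets out from 6 and comes back at 12.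
- Reduction of 6 with NaC10H8 (THF, −78 °C) would give disodium pentacarbonylchromate F11.
- Commercial methyl (E)-3-methoxyacrylate F12 would be saponified to sodium (E)-3-methoxyacrylate F13. Oxalyl chloride would then convert it into (E)-3-methoxyacryloyl chloride F14.
- Acylation of the chromate dianion by the acid chloride at −78 °C would give sodium pentacarbonyl[(E)-3-methoxyacryloyl]chromate F15.
- Exchange with Me4NBr would give tetramethylammonium pentacarbonyl[(E)-3-methoxyacryloyl]chromate F16.
- The conditions of step 4 would lead through pentacarbonyl[(2E)-1-acetoxy-3-methoxyprop-2-en-1-ylidene]chromium F17 to pentacarbonyl[(2E)-1-(benzyloxy)-3-methoxyprop-2-en-1-ylidene]chromium F18.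
- Since alkene geometry is lost on aromatisation, this complex and 3 under the conditions of step 5 converge on 12 and, in the same flask, 13.

Further compounds
F1 | step 5 | pentadecylzinc bromide | CCCCCCCCCCCCCCC[Zn]Br
F2 | step 5 | 5-bromovanillin (bought) | COc1cc(C=O)cc(Br)c1O
F3 | step 5 | 2-bromo-4-formyl-6-methoxyphenyl acetate | COc1cc(C=O)cc(Br)c1OC(C)=O
F4 | step 5 | 4-formyl-2-methoxy-6-pentadecylphenyl acetate | CCCCCCCCCCCCCCCc1cc(C=O)cc(OC)c1OC(C)=O
F5 | step 5 | 4-hydroxy-3-methoxy-5-pentadecylbenzaldehyde | CCCCCCCCCCCCCCCc1cc(C=O)cc(OC)c1O
F6 | step 5 | 2-methoxy-6-pentadecylbenzene-1,4-diol | CCCCCCCCCCCCCCCc1cc(O)cc(OC)c1O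
F7 | step 4 | pentacarbonyl[(2Z)-1,3-dimethoxyprop-2-en-1-ylidene]chromium | CO/C=C\C(OC)=[Cr](=C=O)(=C=O)(=C=O)(=C=O)=C=O
F8 | step 4 | 2,4-dimethoxy-6-pentadecylphenol | CCCCCCCCCCCCCCCc1cc(OC)cc(OC)c1O
F9 | step 4 | 2-methoxy-6-pentadecyl-1,4-benzoquinone | CCCCCCCCCCCCCCCC1=CC(=O)C=C(OC)C1=O
F10 | step 4 | 2-methoxy-6-pentadecylbenzene-1,4-diyl diacetate | CCCCCCCCCCCCCCCc1cc(OC(C)=O)cc(OC)c1OC(C)=O
F11 | step 3 | disodium pentacarbonylchromate | [Na+].[Na+].O=C=[Cr-2](=C=O)(=C=O)(=C=O)=C=O
F12 | step 3 | methyl (E)-3-methoxyacrylate (bought) | CO/C=C/C(=O)OC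
F13 | step 3 | sodium (E)-3-methoxyacrylate | CO/C=C/C(=O)[O-].[Na+]
F14 | step 3 | (E)-3-methoxyacryloyl chloride | CO/C=C/C(=O)Cl
F15 | step 3 | sodium pentacarbonyl[(E)-3-methoxyacryloyl]chromate | CO/C=C/C([O-])=[Cr](=C=O)(=C=O)(=C=O)(=C=O)=C=O.[Na+]
F16 | step 3 | tetramethylammonium pentacarbonyl[(E)-3-methoxyacryloyl]chromate | CO/C=C/C([O-])=[Cr](=C=O)(=C=O)(=C=O)(=C=O)=C=O.C[N+](C)(C)C
F17 | step 3 | pentacarbonyl[(2E)-1-acetoxy-3-methoxyprop-2-en-1-ylidene]chromium | CO/C=C/C(OC(C)=O)=[Cr](=C=O)(=C=O)(=C=O)(=C=O)=C=O
F18 | step 3 | pentacarbonyl[(2E)-1-(benzyloxy)-3-methoxyprop-2-en-1-ylidene]chromium | CO/C=C/C(OCc1ccccc1)=[Cr](=C=O)(=C=O)(=C=O)(=C=O)=C=O
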